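**Retrosynthetic overview**
1. The route rests on the ten-membered ring C1–C10. Its C1=C10 alkene and the C5–OH/C4=C15 unit (the ene product of a C4=C5 alkene) make up a cyclodeca-1,5-diene, which is the thermal opening product of a bicyclo[2.2.0]hexane (C1, C2, C3, C4, C5, C10) fused to a six-membered ring B (C5–C10).
2. Key disconnection: C1–C10 and C4–C5, made by [2+2] photocycloaddition of ring B enone ester 10 (C5=C10, C6=O) with 1-methylcyclobutene 12; heat later cleaves C5–C10 and C1–C4.
3. Enone 10 comes from (−)-quinic acid: its C3–O becomes C8–OTBS, its C4 takes the acetate arm (C7) by Wittig olefination and hydroxyl-directed hydrogenation, its C5–OH becomes the C6 ketone, and its C1 becomes the ester-bearing C10.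
4. After the key step: C6 reduction, then the 6,12-lactone and the C11 methylene on the saturated tricycle, cycloreversion, C8 angelate, and last the singlet-oxygen ene reaction at C4=C5.
5. Ring order: ring B (chiral pool), central cyclobutane (step 9), γ-lactone (step 11), ten-membered ring (step 13).

Key step: step 9

Assumption: germacrane numbering is used for all compounds (quinic acid C1, C2, C3, C4, C5, C6 = C10, C9, C8, C7, C6, C5), and 1-methylcyclobutene is made, not bought.

Step 1
Reactants: 1 (−)-quinic acid
Product: 2 quinide (bridged γ-lactone from the C10 carboxyl to O6)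
Conditions: p-TsOH·H2O (cat.), toluene/DMF, reflux, Dean–Stark
Reagents that add atoms: none
Why: Acid-catalysed lactonisation joins the carboxyl group to the only hydroxyl that is cis and 1,3 to it and removes water azeotropically, without touching a stereocentre.

Step 2
Reactants: 2 quinide
Product: 3 quinide mono-TBS ether (silyl ether on the equatorial secondary hydroxyl, the future O8)
Conditions: TBSCl (1.1 equiv), imidazole, DMF, 0 °C
Reagents that add atoms: tert-butyldimethylsilyl chloride, CC(C)(C)[Si](C)(C)Cl
Why: Silylation with a bulky chlorosilane should select the equatorial secondary hydroxyl over the axial secondary and the tertiary hydroxyl on steric grounds.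

Step 3
Reactants: 3 quinide mono-TBS ether
Product: 4 keto lactone (ketone at the future C7)
Conditions: Dess–Martin periodinane, CH2Cl2, rt
Reagents that add atoms: none
Why: Dess–Martin oxidation converts the one remaining secondary alcohol into the ketone under neutral conditions that leave the tertiary alcohol, the lactone and the silyl ether alone.

Step 4
Reactants: 4 keto lactone; 5 tert-butyl (triphenylphosphoranylidene)acetate
Product: 6 (E)-alkylidene lactone (C7=CH–CO2tBu, ester on the C6 side)
Conditions: toluene, 90 °C
Reagents that add atoms: none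
Why: Wittig olefination of an α-alkoxy ketone with a stabilised ylide runs without base, as with uloses, and the ester should settle on the side of C6, whose in-plane substituent is only hydrogen; the geometry is erased in step 6.

Step 5
Reactants: 6 (E)-alkylidene lactone
Product: 7 methyl ester diol (C10 bears OH and CO2Me, allylic C6–OH free)
Conditions: K2CO3 (0.2 equiv), MeOH, 0 °C, then AcOH
Reagents that add atoms: methanol, CO
Why: Base-catalysed transesterification opens the strained bridged lactone to the methyl ester much faster than the freed C6 alkoxide can attack the hindered tert-butyl enoate, so the butenolide should not form if the reaction is quenched cold as soon as 6 is consumed.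

Step 6
Reactants: 7 methyl ester diol
Product: 8 saturated diol diester (acetate arm at C7 cis to C8–OTBS and trans to C6–OH)
Conditions: H2 (1 atm), [Ir(cod)(PCy3)(py)]PF6 (5 mol %), CH2Cl2, rt
Reagents that add atoms: none
Why: Hydroxyl-directed hydrogenation with the cationic monovalent iridium catalyst delivers hydrogen to C7 from the face of the allylic C6–OH, which is also the face away from the C8 silyloxy group, so the acetate arm ends cis to C8–OTBS.

Step 7
Reactants: 8 saturated diol diester
Product: 10 methyl (4R,5R)-5-(tert-butyldimethylsilyloxy)-4-(2-tert-butoxy-2-oxoethyl)-3-oxocyclohex-1-ene-1-carboxylate (ring B enone ester), via beta-hydroxy ketone 9 (not isolated)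
Conditions: pyridinium chlorochromate C5H5NH[CrO3Cl], pyridine, 4 Å molecular sieves, CH2Cl2, rt
Reagents that add atoms: none
Why: Chromate oxidation of the secondary C6–OH gives a β-hydroxy ketone that loses the tertiary C10 hydroxyl by E1cB elimination under the buffered conditions (the dehydroquinate-to-dehydroshikimate type of dehydration), while the weak base leaves C7 and the β-silyloxy group untouched.

Step 8
Reactants: 11 methylenecyclobutane
Product: 12 1-methylcyclobutene
Conditions: KOtBu (cat.), DMSO, 70 °C, sealed vessel; spinning-band distillation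
Reagents that add atoms: none
Why: Base-catalysed prototropic isomerisation moves the double bond into the ring to the trisubstituted alkene, which is favoured at equilibrium.

Step 9
Reactants: 10 ring B enone ester; 12 1-methylcyclobutene
Product: 13 cis-anti-cis tricyclic photoadduct (C6 ketone; new bonds C1–C10 and C4–C5; CH3 on C4; CO2Me on C10; cyclobutane on the face of ring B opposite to the C7 arm and C8–OTBS)
Conditions: hν (medium-pressure Hg lamp, uranium-glass filter, λ > 330 nm), 12 (15 equiv), CH2Cl2, −40 °C, degassed
Reagents that add atoms: none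
Why: Excitation of the 3-carbomethoxy enone above 300 nm and intersystem crossing give the twisted triplet, which adds to the strained alkene through a triplet 1,4-biradical that recombines to the cyclobutane; the closest known reaction type is the enone–cyclobutene [2+2] photocycloaddition used in photo-thermal metathesis routes to germacranes. The only ring closed is the central cyclobutane (C1, C4, C5, C10), formed intermolecularly by the C1–C10 and C4–C5 bonds, the second by radical recombination, cis-fused both to ring B and to the cyclobutene ring. At C5 and C10 the cyclobutene should add to the face of ring B anti to the C7 arm and the C8 silyloxy group, which lie on the same face, and the cis 6/4 fusion follows from the strain of the alternative; at C1 and C4 the cis relation is fixed by the cyclobutene ring, whose CH2CH2 bridge should turn away from ring B (anti) because the syn arrangement presses it against C6 and C9. The step needs head-to-head regiochemistry (methyl-bearing C4 to C5): closure between C10 and C4 would join two fully substituted carbons, whereas either order of bond formation to the wanted adduct passes through a tertiary radical and closes at a CH carbon. An excess of 12 at low temperature suppresses enone dimerisation, and the long-wavelength filter keeps the ester groups and the product ketone unexcited.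

Step 10
Reactants: 13 tricyclic photoadduct
Product: 14 C6 alcohol (OH cis to C4 and trans to the C7 arm)
Conditions: NaBH4, MeOH/CH2Cl2, −40 to −10 °C
Reagents that add atoms: none
Why: Borohydride reduction of the ketone should take place from the face opposite the cyclobutane, whose C4 methyl group and axial C10–C1 bond cover the other face, which puts the new hydroxyl trans to the C7 arm, and the esters are inert to NaBH4.

Step 11
Reactants: 14 C6 alcohol
Product: 15 tetracyclic trans-fused γ-lactone (O6 to C12)
Conditions: camphorsulfonic acid (0.2 equiv), benzene, 60 °C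
Reagents that add atoms: none
Why: Acid-catalysed intramolecular transesterification (lactonisation) of the γ-hydroxy tert-butyl ester closes the trans-fused γ-lactone with loss of tert-butanol, and the catalytic anhydrous acid spares the silyl ether, so C8–O cannot compete.

Step 12
Reactants: 15 tetracyclic γ-lactone
Product: 18 tetracyclic α-methylene γ-lactone, via Mannich base 16 (not isolated), via ammonium iodide 17 (not isolated)
Conditions: LiN(iPr)2, THF, −78 °C; CH2=NMe2+ I−, −78 °C to rt; MeI, MeOH, rt; NaHCO3 (aq), EtOAc
Reagents that add atoms: N,N-dimethylmethyleneiminium iodide (Eschenmoser's salt), C=[N+](C)C.[I-]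
Why: Eschenmoser methylenation (enolate Mannich reaction, quaternisation, Hofmann-type elimination) should be clean here because the lactone α-CH2 is the only enolisable position, the C10 ester standing on a quaternary carbon.

Step 13
Reactants: 18 tetracyclic α-methylene γ-lactone
Product: 19 cyclodeca-1(10),4-diene lactone (C1=C10 ring-cis, C4=C5 ring-trans, 8-OTBS)
Conditions: toluene (0.005 M), BHT (cat.), sealed base-washed tube, 190 °C
Reagents that add atoms: none
Why: Thermal cycloreversion of the bicyclo[2.2.0]hexane starts with homolysis of the strained C1–C4 bond, and the cyclohexane-1,4-diyl then cleaves the fully substituted C5–C10 bond through the chair that carries C9 axial and the ester and C6 equatorial, which should give C1=C10 ring-cis and C4=C5 ring-trans.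

Step 14
Reactants: 19 cyclodecadiene lactone
Product: 20 C8 alcohol
Conditions: HF·pyridine, pyridine, THF, 0 °C to rt
Reagents that add atoms: none
Why: Fluoride cleavage of the secondary silyl ether under buffered acidic conditions frees C8–OH without a basic alkoxide that could add to the α-methylene lactone or translactonise.

Step 15
Reactants: 20 C8 alcohol; 21 angelic acid
Product: 23 C8 angelate, via mixed anhydride 22 (not isolated)
Conditions: 21, 2,4,6-trichlorobenzoyl chloride, Et3N, toluene, rt; then 20, toluene, 80 °C
Reagents that add atoms: none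
Why: Yamaguchi-type mixed-anhydride esterification acylates the only free hydroxyl, and leaving out a nucleophilic catalyst should avoid the addition–elimination path that turns angelates into tiglates.

Step 16
Reactants: 23 C8 angelate
Product: 25 CNP0163095.1 (target), via allylic hydroperoxide 24 (not isolated)
Conditions: O2, hν (visible), tetraphenylporphyrin (cat.), CH2Cl2, −20 °C; then PPh3, 0 °C
Reagents that add atoms: oxygen, O=O
Why: The Schenck ene reaction of singlet oxygen should take the only electron-rich alkene, attack C5 on the outer face of the ring-trans C4=C5 bond (C6–H lies in the alkene plane and C7 on the inner face, so the new C5–O bond is trans to C6–O) and abstract hydrogen from the C15 methyl on the more crowded side of the alkene, after which phosphine reduction of the hydroperoxide gives the C5 alcohol.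

**Compound list**
1 | (−)-quinic acid, (1S,3R,4S,5R)-1,3,4,5-tetrahydroxycyclohexane-1-carboxylic acid | C1[C@@H](O)[C@H](O)[C@H](O)C[C@]1(C(=O)O)O | starting material
2 | quinide, (1S,3R,4R,5R)-1,3,4-trihydroxy-6-oxabicyclo[3.2.1]octan-7-one | C1[C@@H]2[C@H](O)[C@H](O)C[C@@]1(O)C(=O)O2 | intermediate
3 | quinide mono-TBS ether (silyl ether on the equatorial secondary OH, future O8) | C1[C@@H]2[C@H](O)[C@H](O[Si](C)(C)C(C)(C)C)C[C@@]1(O)C(=O)O2 | intermediate
4 | keto lactone (ketone at future C7) | C1[C@@H]2C(=O)[C@H](O[Si](C)(C)C(C)(C)C)C[C@@]1(O)C(=O)O2 | intermediate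
5 | tert-butyl (triphenylphosphoranylidene)acetate | CC(C)(C)OC(=O)C=P(c1ccccc1)(c1ccccc1)c1ccccc1 | starting material
6 | (E)-alkylidene lactone (C7=CH–CO2tBu, ester on the C6 side) | C1[C@@H]2/C(=C\C(=O)OC(C)(C)C)[C@H](O[Si](C)(C)C(C)(C)C)C[C@@]1(O)C(=O)O2 | intermediate
7 | methyl ester diol (C10: OH and CO2Me; C6–OH; C7 alkylidene; C8–OTBS) | C1[C@@H](O)/C(=C\C(=O)OC(C)(C)C)[C@H](O[Si](C)(C)C(C)(C)C)C[C@@]1(O)C(=O)OC | intermediate
8 | saturated diol diester (C7 arm cis to C8–OTBS, trans to C6–OH) | C1[C@@H](O)[C@H](CC(=O)OC(C)(C)C)[C@H](O[Si](C)(C)C(C)(C)C)C[C@@]1(O)C(=O)OC | intermediate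
9 | β-hydroxy ketone (C6 ketone, C10 tertiary OH) | C1C(=O)[C@H](CC(=O)OC(C)(C)C)[C@H](O[Si](C)(C)C(C)(C)C)C[C@@]1(O)C(=O)OC | intermediate
10 | methyl (4R,5R)-5-(tert-butyldimethylsilyloxy)-4-(2-tert-butoxy-2-oxoethyl)-3-oxocyclohex-1-ene-1-carboxylate (ring B enone ester) | O=C1[C@H](CC(=O)OC(C)(C)C)[C@H](O[Si](C)(C)C(C)(C)C)CC(C(=O)OC)=C1 | intermediate
11 | methylenecyclobutane | C=C1CCC1 | starting material
12 | 1-methylcyclobutene | CC1=CCC1 | intermediate
13 | cis-anti-cis tricyclic photoadduct (C6 ketone, bicyclo[2.2.0]hexane C1–C4/C5/C10) | O=C1[C@H](CC(=O)OC(C)(C)C)[C@H](O[Si](C)(C)C(C)(C)C)C[C@@]2(C(=O)OC)[C@@H]3CC[C@]3(C)[C@@H]12 | intermediate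
14 | C6 alcohol of 13 (OH trans to the C7 arm) | O[C@H]1[C@H](CC(=O)OC(C)(C)C)[C@H](O[Si](C)(C)C(C)(C)C)C[C@@]2(C(=O)OC)[C@@H]3CC[C@]3(C)[C@@H]12 | intermediate
15 | tetracyclic trans-fused 6,12-γ-lactone | O=C1O[C@H]2[C@H](C1)[C@H](O[Si](C)(C)C(C)(C)C)C[C@@]3(C(=O)OC)[C@@H]4CC[C@]4(C)[C@@H]23 | intermediate
16 | Mannich base, C11 dimethylaminomethyl lactone (C11 epimers) | CN(C)CC1C(=O)O[C@H]2[C@H]1[C@H](O[Si](C)(C)C(C)(C)C)C[C@@]3(C(=O)OC)[C@@H]4CC[C@]4(C)[C@@H]23 | intermediate
17 | trimethylammonium iodide of 16 | C[N+](C)(C)CC1C(=O)O[C@H]2[C@H]1[C@H](O[Si](C)(C)C(C)(C)C)C[C@@]3(C(=O)OC)[C@@H]4CC[C@]4(C)[C@@H]23.[I-] | intermediate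
18 | tetracyclic α-methylene γ-lactone | C=C1C(=O)O[C@H]2[C@H]1[C@H](O[Si](C)(C)C(C)(C)C)C[C@@]3(C(=O)OC)[C@@H]4CC[C@]4(C)[C@@H]23 | intermediate
19 | 8-O-TBS cyclodeca-1(10),4-diene 6,12-lactone (C1=C10 ring-cis, C4=C5 ring-trans) | C=C1C(=O)O[C@@H]2/C=C(C)/CC/C=C(C(=O)OC)\C[C@@H](O[Si](C)(C)C(C)(C)C)[C@@H]12 | intermediate
20 | C8 alcohol of 19 | C=C1C(=O)O[C@@H]2/C=C(C)/CC/C=C(C(=O)OC)\C[C@@H](O)[C@@H]12 | intermediate
21 | angelic acid, (Z)-2-methylbut-2-enoic acid | C/C=C(/C)C(=O)O | starting material
22 | angelic 2,4,6-trichlorobenzoic anhydride | C/C=C(/C)C(=O)OC(=O)c1c(Cl)cc(Cl)cc1Cl | intermediate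
23 | C8 angelate of 20 | C=C1C(=O)O[C@@H]2/C=C(C)/CC/C=C(C(=O)OC)\C[C@@H](OC(=O)/C(C)=C\C)[C@@H]12 | intermediate
24 | C5 hydroperoxide with C4=C15 | C=C1C(=O)O[C@H]2[C@H]1[C@H](OC(=O)/C(C)=C\C)C/C(C(=O)OC)=C\CCC(=C)[C@@H]2OO | intermediate
25 | CNP0163095.1 | C=C1C(=O)O[C@H]2[C@H]1[C@H](OC(=O)/C(C)=C\C)C/C(C(=O)OC)=C\CCC(=C)[C@@H]2O | target

**Step count and risks**
Total step count: 16. Longest linear sequence: 15 steps (1–7 and 9–16).

Steps most likely to fail:

Step 9. The photocycloaddition may leak to the head-to-tail orientation (the methyl-bearing carbon bonding to C10), and the facial selectivity set by the C7 and C8 substituents may be incomplete. The fallback sets out from 10 and changes the alkene partner to an electron-poor cyclobutene, methyl cyclobut-1-ene-1-carboxylate (COC(=O)C1=CCC1), whose substituted carbon is known to bond to the enone α-carbon. Irradiation should give the C4-carbomethoxy photoadduct F1. NaBH4 reduction, with closure of the C6 alkoxide onto the new ester, gives the γ-lactone F2. iBu2AlH (1 equiv, −78 °C) gives the lactol F3, and ethane-1,2-dithiol with Zn(OTf)2 opens it to the hydroxy dithiolane F4. Raney Ni desulfurisation turns the dithiolane carbon into the C4 methyl group, and the sequence comes back to the route at 14.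

Step 13. The diradical may partition through the other chair (C1=C10 ring-trans), the diene may undergo Cope rearrangement at the temperature needed, and the exocyclic acrylate may be lost by radical polymerisation. The fallback sets out from 15 and carries the methylene group through the pyrolysis in masked form. Step 12 is stopped at the Mannich base 16, which is isolated and thermolysed with short contact time to the amino diene F5. Quaternisation with MeI gives the ammonium iodide F6, and NaHCO3 elimination comes back to the route at 19.

Step 10. Hydride may be delivered from the cyclobutane face, since the axial C7 arm also hinders the wanted trajectory, and this would set C6 with the hydroxyl cis to the arm. The fallback sets out from 13 and corrects C6 by substitution instead of by reduction. The C6 epimer F7 (the product of the wrong-face reduction, or made on purpose with LiBH(sBu)3) is inverted by Mitsunobu esterification (PPh3, diisopropyl azodicarboxylate, 4-nitrobenzoic acid) to the 4-nitrobenzoate F8. K2CO3 in MeOH then releases the alcohol and comes back to the route at 14.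

**Further compounds**
F1 | step 9 | C4-carbomethoxy photoadduct (13 with CO2Me in place of the C4 methyl) | O=C1[C@H](CC(=O)OC(C)(C)C)[C@H](O[Si](C)(C)C(C)(C)C)C[C@@]2(C(=O)OC)[C@@H]3CC[C@]3(C(=O)OC)[C@@H]12
F2 | step 9 | γ-lactone between O6 and the C4 carboxyl carbon | O=C1O[C@H]2[C@H](CC(=O)OC(C)(C)C)[C@H](O[Si](C)(C)C(C)(C)C)C[C@@]3(C(=O)OC)[C@@H]4CC[C@@]14[C@@H]23
F3 | step 9 | lactol of F2 | OC1O[C@H]2[C@H](CC(=O)OC(C)(C)C)[C@H](O[Si](C)(C)C(C)(C)C)C[C@@]3(C(=O)OC)[C@@H]4CC[C@@]14[C@@H]23
F4 | step 9 | C6 alcohol with a 1,3-dithiolan-2-yl group on C4 | O[C@H]1[C@H](CC(=O)OC(C)(C)C)[C@H](O[Si](C)(C)C(C)(C)C)C[C@@]2(C(=O)OC)[C@@H]3CC[C@]3(C4SCCS4)[C@@H]12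
F5 | step 13 | amino cyclodecadiene lactone (thermolysed Mannich base) | CN(C)CC1C(=O)O[C@@H]2/C=C(C)/CC/C=C(C(=O)OC)\C[C@@H](O[Si](C)(C)C(C)(C)C)[C@@H]12
F6 | step 13 | trimethylammonium iodide of F5 | C[N+](C)(C)CC1C(=O)O[C@@H]2/C=C(C)/CC/C=C(C(=O)OC)\C[C@@H](O[Si](C)(C)C(C)(C)C)[C@@H]12.[I-]
F7 | step 10 | C6 epimer of 14 (OH cis to the C7 arm) | O[C@@H]1[C@H](CC(=O)OC(C)(C)C)[C@H](O[Si](C)(C)C(C)(C)C)C[C@@]2(C(=O)OC)[C@@H]3CC[C@]3(C)[C@@H]12
F8 | step 10 | 4-nitrobenzoate of 14 | O=C(O[C@H]1[C@H](CC(=O)OC(C)(C)C)[C@H](O[Si](C)(C)C(C)(C)C)C[C@@]2(C(=O)OC)[C@@H]3CC[C@]3(C)[C@@H]12)c1ccc(cc1)[N+](=O)[O-]
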